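## Retrosynthetic overview

- **Feature.** In ring A (C1'–C6'), the C6' CH2O group (C8') and the side-chain carbon C5 on C1' stand cis on two adjacent, fully substituted carbons. C8'–O–C5(=O) can therefore be closed to a five-membered lactone in which C1' is the ketone of an α-keto lactone.
- **Endgame.** C3–C4 comes from a Stille coupling. The C8'O–acyl bond comes from esterification with an HMG half ester made from (R)-mevalonolactone. C4≡C5 comes from the lactone carbonyl (DIBAL-H, Ohira–Bestmann).
- **Key disconnection C1'–C2'.** The (Z)-β-iodoenone arm on C6' of keto lactone 12 is closed onto the C1' ketone with CrCl2/NiCl2, and the forced cis ring fusion relays C6' to C1'.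
- **Source of 12.** It comes from dimethyl (R)-malate. Two Fráter–Seebach alkylations set C6', ester differentiation closes the lactone, and an enyne arm is unmasked to the ynone and hydroiodinated.
- **Ring order.** The γ-lactone forms in step 5 and ring A in step 9; the lactone is opened again in step 12.

Key step: step 9

Remark: abscisic acid locants are used (ring A = C1'–C6', C7' = CH3 on C2', C8' = CH2O and C9' = CH3 on C6', side chain C1–C5). The CIP descriptor of the HMG carbinol changes along 20 → 21–28 → 29/30 only because substituent priorities change.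

Assumption: lactol 15 should form as a mixture of anomers and is drawn without configuration at the anomeric carbon, which becomes sp-hybridised in step 12.

## Route

**Step 1**
Reactants: 1 dimethyl (R)-malate; 2 2,3-dibromopropene
Product: 3 dimethyl (2R,3S)-3-(2-bromoprop-2-en-1-yl)-2-hydroxybutanedioate
Conditions: LDA (2.2 equiv), THF, −78 → −20 °C; 2 (1.3 equiv), −78 → −10 °C; then AcOH
Reagents that add atoms: none
Why: Fráter–Seebach alkylation, in which the chelated dilithio alkoxide–enolate of the β-hydroxy ester should take up the allylic bromide at C3 on the face away from the C2 ester group (anti product), and the C3 centre made here is erased again by the enolisation of step 3, so its purity does not matter.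

**Step 2**
Reactants: 3 dimethyl (2R,3S)-3-(2-bromoprop-2-en-1-yl)-2-hydroxybutanedioate; 4 propyne
Product: 5 dimethyl (2R,3S)-2-hydroxy-3-(2-methylidenepent-3-yn-1-yl)butanedioate
Conditions: PdCl2(PPh3)2 (3 mol %), CuI (6 mol %), Et3N, THF, sealed tube, 45 °C
Reagents that add atoms: none
Why: Sonogashira coupling of a 2-bromo-1-alkene with a terminal alkyne is routine, tolerates the free hydroxyl and the esters, creates no stereocentre and removes the base-sensitive alkenyl bromide before the second enolisation.

**Step 3**
Reactants: 5 dimethyl (2R,3S)-2-hydroxy-3-(2-methylidenepent-3-yn-1-yl)butanedioate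
Product: 6 dimethyl (2R,3R)-2-hydroxy-3-methyl-3-(2-methylidenepent-3-yn-1-yl)butanedioate
Conditions: LDA (2.3 equiv), THF, −78 → −15 °C; MeI (4 equiv), −78 → 0 °C; then AcOH
Reagents that add atoms: iodomethane, CI
Why: Second Fráter–Seebach alkylation, in which the same lithium chelate now holds the enyne arm in the enolate plane and MeI should again enter anti to the C2 ester group, so that the quaternary carbon (future C6') is set as 3R under control of the malate carbinol centre.

**Step 4**
Reactants: 6 dimethyl (2R,3R)-2-hydroxy-3-methyl-3-(2-methylidenepent-3-yn-1-yl)butanedioate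
Product: 7 (2R,3R)-2-hydroxy-4-methoxy-3-methyl-3-(2-methylidenepent-3-yn-1-yl)-4-oxobutanoic acid
Conditions: KOH (1.05 equiv), MeOH/H2O, 0 → 23 °C; then 1 M HCl to pH 2
Reagents that add atoms: potassium hydroxide, [K+].[OH-]
Why: Chemoselective saponification, since one equivalent of hydroxide should attack only the unhindered, inductively activated α-hydroxy ester at C1 while the C4 ester is shielded by the new quaternary carbon.

**Step 5**
Reactants: 7 (2R,3R)-2-hydroxy-4-methoxy-3-methyl-3-(2-methylidenepent-3-yn-1-yl)-4-oxobutanoic acid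
Product: 9 (3R,4S)-3-hydroxy-4-methyl-4-(2-methylidenepent-3-yn-1-yl)oxolan-2-one, via dihydroxy acid 8 (not isolated)
Conditions: LiEt3BH (5 equiv), THF, 0 → 23 °C; then 2 M HCl, 23 °C
Reagents that add atoms: none
Why: Hydride reduction of the hindered ester while the carboxylate is protected by its charge, followed by acid-induced lactonisation favoured by the gem-disubstitution (pantolactone-type closure), should give the γ-lactone with both stereocentres untouched and the hydroxyl trans to the enyne arm.

**Step 6**
Reactants: 9 (3R,4S)-3-hydroxy-4-methyl-4-(2-methylidenepent-3-yn-1-yl)oxolan-2-one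
Product: 10 (3R,4S)-3-hydroxy-4-methyl-4-(2-oxopent-3-yn-1-yl)oxolan-2-one
Conditions: O3, CH2Cl2, −78 °C (Sudan Red 7B end point); Me2S, −78 → 23 °C
Reagents that add atoms: ozone, [O-][O+]=O
Why: Ozonolysis is much faster at the 1,1-disubstituted alkene than at the conjugated alkyne, so dye-controlled dosing and reductive work-up with Me2S (a phosphine would isomerise the ynone) should deliver the ynone, and the trans hydroxyl cannot close a hemiketal on the new ketone.

**Step 7**
Reactants: 10 (3R,4S)-3-hydroxy-4-methyl-4-(2-oxopent-3-yn-1-yl)oxolan-2-one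
Product: 11 (3R,4S)-3-hydroxy-4-[(3Z)-4-iodo-2-oxopent-3-en-1-yl]-4-methyloxolan-2-one
Conditions: NaI (1.5 equiv), AcOH, 23 °C, dark
Reagents that add atoms: sodium iodide, [Na+].[I-]
Why: Hydroiodination of an ynone (conjugate addition of iodide and protonation of the iodoallenol, net anti addition) is known to give the (Z)-β-iodoenone under mild kinetic conditions, which places iodine cis to the C4' carbonyl as the ring closure requires.

**Step 8**
Reactants: 11 (3R,4S)-3-hydroxy-4-[(3Z)-4-iodo-2-oxopent-3-en-1-yl]-4-methyloxolan-2-one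
Product: 12 (4S)-4-[(3Z)-4-iodo-2-oxopent-3-en-1-yl]-4-methyloxolane-2,3-dione
Conditions: Dess–Martin periodinane (1.3 equiv), CH2Cl2, 0 → 23 °C; filtration through silica
Reagents that add atoms: none
Why: Dess–Martin oxidation turns the α-hydroxy lactone into the non-enolisable α-keto lactone under neutral, water-free conditions that leave the iodoenone geometry alone, and it is placed last so that the reactive 1,2-dicarbonyl unit meets no nucleophile before the ring closure.

**Step 9**
Reactants: 12 (4S)-4-[(3Z)-4-iodo-2-oxopent-3-en-1-yl]-4-methyloxolane-2,3-dione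
Product: 13 (3aS,7aR)-7a-hydroxy-3a,7-dimethyl-3,3a,4,7a-tetrahydro-2-benzofuran-1,5-dione (cis-fused hydroxy enone lactone)
Conditions: CrCl2 (6 equiv), NiCl2 (5 mol %), degassed DMF, 0.01 M, 23 °C; then H2O/EtOAc
Reagents that add atoms: none
Why: Proposed new method: CrCl2 reduces NiCl2 to zerovalent nickel, which inserts into the C2'–I bond of 12, the alkenyl group passes to trivalent chromium, the alkenylchromium adds to the C1' ketone and the chromium alkoxide is hydrolysed on work-up. The closest known reaction type is the intramolecular Nozaki–Hiyama–Kishi cyclisation of iodoalkenyl aldehydes (with the chromium-mediated coupling of (Z)-β-iodoacrylates and aldehydes as proof that a carbonyl group cis to the metal is tolerated); ketones are normally too unreactive, and the proposal rests on the adjacent lactone carbonyl, which should make the non-enolisable C1' ketone about as electrophilic as an aldehyde, and on intramolecularity. Ring A closes in a 6-exo-trig mode with respect to the C1'=O bond, with C2'=C3' ending up cis inside the ring; only the Z organometallic can reach C1', and any E isomer can drain back through its chromium allenolate. The one new stereocentre, C1', is controlled by C6': the four-atom tether starts on one face of the lactone ring and can bring C2' only to that face of the neighbouring ketone, so the 6-5 system must be cis-fused, with OH cis to the C6' methyl group and the lactone carbonyl (future C5) cis to C8'H2O. Chemoselectivity is needed for the ketone over the lactone and enone carbonyls, which is secured by its 1,2-dicarbonyl activation and by ring size (attack on the lactone carbonyl would need a seven-membered ring), and for C–I activation over one-electron reduction of the dicarbonyl unit, which is secured by the very easily reduced β-iodoenone and the nickel catalyst.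

**Step 10**
Reactants: 13 (3aS,7aR)-7a-hydroxy-3a,7-dimethyl-3,3a,4,7a-tetrahydro-2-benzofuran-1,5-dione
Product: 14 C4' ethylene ketal of 13 (spiro-1,3-dioxolane at the former enone carbonyl, 3aS,7aR)
Conditions: (TMSOCH2)2 (3 equiv), TMSOTf (10 mol %), CH2Cl2, −78 → −20 °C; pyridine quench
Reagents that add atoms: 1,2-bis(trimethylsilyloxy)ethane, C[Si](C)(C)OCCO[Si](C)(C)C
Why: Noyori ketalisation under aprotic low-temperature conditions protects the C4' carbonyl without moving the C2'=C3' bond (C1' bears no hydrogen), and the lactone and the hindered tertiary alcohol should not react.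

**Step 11**
Reactants: 14 C4' ethylene ketal of 13
Product: 15 lactol of 14 (C5 hemiacetal, anomeric mixture)
Conditions: DIBAL-H (2.5 equiv), CH2Cl2, −78 °C; aq Rochelle salt
Reagents that add atoms: none
Why: Partial reduction of a γ-lactone with DIBAL-H stops at the tetrahedral aluminium lactolate at −78 °C, the first equivalent being used up by the tertiary hydroxyl, and the new anomeric centre is of no consequence.

**Step 12**
Reactants: 15 lactol of 14
Product: 16 (8R,9S)-8-ethynyl-9-(hydroxymethyl)-7,9-dimethyl-1,4-dioxaspiro[4.5]dec-6-en-8-ol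
Conditions: dimethyl (1-diazo-2-oxopropyl)phosphonate (2.5 equiv), K2CO3 (3 equiv), MeOH, 0 → 23 °C
Reagents that add atoms: dimethyl (1-diazo-2-oxopropyl)phosphonate, CC(=O)C(=[N+]=[N-])P(=O)(OC)OC
Why: Ohira–Bestmann (Seyferth–Gilbert) homologation works on lactols through their open hydroxy aldehyde form, so C5 gains the alkyne carbon C4 by 1,2-hydrogen shift in the alkylidene carbene while C8'–OH is set free and C1' and C6' stay untouched.

**Step 13**
Reactants: 17 (R)-mevalonolactone
Product: 19 benzyl (3R)-3,5-dihydroxy-3-methylpentanoate, via potassium (R)-mevalonate 18 (not isolated)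
Conditions: KOH (1.0 equiv), MeOH/H2O, 23 °C; concentrate; BnBr (1.1 equiv), DMF, 23 °C
Reagents that add atoms: potassium hydroxide, [K+].[OH-]; benzyl bromide, BrCc1ccccc1
Why: Saponification of the δ-lactone and SN2 benzylation of the carboxylate fix the open form of mevalonate as its benzyl ester without touching the tertiary carbinol centre.

**Step 14**
Reactants: 19 benzyl (3R)-3,5-dihydroxy-3-methylpentanoate
Product: 20 (3R)-5-(benzyloxy)-3-hydroxy-3-methyl-5-oxopentanoic acid
Conditions: TEMPO (10 mol %), PhI(OAc)2 (2.3 equiv), MeCN/H2O, 23 °C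
Reagents that add atoms: water, O
Why: TEMPO/PhI(OAc)2 oxidation in aqueous acetonitrile takes the primary alcohol through the aldehyde hydrate to the acid faster than the hydroxy ester should relactonise and cannot touch the tertiary alcohol.

**Step 15**
Reactants: 20 (3R)-5-(benzyloxy)-3-hydroxy-3-methyl-5-oxopentanoic acid
Product: 21 benzyl 2-(trimethylsilyl)ethyl (3S)-3-hydroxy-3-methylpentanedioate
Conditions: 2-(trimethylsilyl)ethanol (1.5 equiv), DIC (1.2 equiv), DMAP (10 mol %), CH2Cl2, 0 → 23 °C
Reagents that add atoms: 2-(trimethylsilyl)ethanol, C[Si](C)(C)CCO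
Why: Steglich esterification of the free acid gives the mixed diester, the tertiary hydroxyl being too hindered to compete.

**Step 16**
Reactants: 21 benzyl 2-(trimethylsilyl)ethyl (3S)-3-hydroxy-3-methylpentanedioate
Product: 22 (3S)-3-hydroxy-3-methyl-5-oxo-5-[2-(trimethylsilyl)ethoxy]pentanoic acid
Conditions: H2 (1 atm), Pd/C, EtOAc, 23 °C
Reagents that add atoms: none
Why: Hydrogenolysis cleaves only the benzyl ester, so the carboxyl group that was C1 of (R)-mevalonate is freed and the two arms of the HMG unit are told apart in the sense needed for the 3R ester of the target.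

**Step 17**
Reactants: 16 (8R,9S)-8-ethynyl-9-(hydroxymethyl)-7,9-dimethyl-1,4-dioxaspiro[4.5]dec-6-en-8-ol; 22 (3S)-3-hydroxy-3-methyl-5-oxo-5-[2-(trimethylsilyl)ethoxy]pentanoic acid
Product: 23 [(8R,9S)-8-ethynyl-8-hydroxy-7,9-dimethyl-1,4-dioxaspiro[4.5]dec-6-en-9-yl]methyl 2-(trimethylsilyl)ethyl (3S)-3-hydroxy-3-methylpentanedioate
Conditions: 22 (1.3 equiv), DIC (1.5 equiv), DMAP (0.3 equiv), CH2Cl2, 0 → 23 °C
Reagents that add atoms: none
Why: Steglich esterification should acylate only the primary C8' hydroxyl, since both tertiary hydroxyls (C1' and HMG C3) are far more hindered, and no stereocentre is touched.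

**Step 18**
Reactants: 23 C8' HMG ester of alkyne 16
Product: 24 (E)-alkenylstannane of 23 (C1'–CH=CH–SnBu3)
Conditions: Bu3SnH (1.3 equiv), PdCl2(PPh3)2 (3 mol %), THF, 0 → 23 °C
Reagents that add atoms: tributyltin hydride, CCCC[SnH](CCCC)CCCC
Why: Palladium-catalysed hydrostannylation is a syn addition that places tin on the terminal carbon of an alkyne flanked by a fully substituted carbinol, which should give the (E)-alkenylstannane.

**Step 19**
Reactants: 25 but-2-ynoic acid
Product: 26 (2Z)-3-iodobut-2-enoic acid
Conditions: NaI (1.6 equiv), AcOH, 110 °C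
Reagents that add atoms: sodium iodide, [Na+].[I-]
Why: Hydroiodination of but-2-ynoic acid with NaI in hot acetic acid is a known net anti addition that gives the (Z)-3-iodo acid.

**Step 20**
Reactants: 26 (2Z)-3-iodobut-2-enoic acid
Product: 27 2-(trimethylsilyl)ethyl (2Z)-3-iodobut-2-enoate
Conditions: 2-(trimethylsilyl)ethanol (1.2 equiv), DIC (1.1 equiv), DMAP (10 mol %), CH2Cl2, 0 → 23 °C
Reagents that add atoms: 2-(trimethylsilyl)ethanol, C[Si](C)(C)CCO
Why: Steglich esterification takes place at the carboxyl group only and does not affect the alkene geometry.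

**Step 21**
Reactants: 24 (E)-alkenylstannane of 23; 27 2-(trimethylsilyl)ethyl (2Z)-3-iodobut-2-enoate
Product: 28 bis[2-(trimethylsilyl)ethyl] ester C4' ethylene ketal of the target ((2Z,4E)-dienoate)
Conditions: Pd2(dba)3 (5 mol %), AsPh3 (20 mol %), NMP, 23 → 40 °C
Reagents that add atoms: none
Why: Stille coupling proceeds with retention at both alkenyl partners, so the 4E stannane and the 2Z iodide should give the (2Z,4E)-dienoate under neutral conditions that spare the ketal, the esters and the free hydroxyls.

**Step 22**
Reactants: 28 bis[2-(trimethylsilyl)ethyl] ester C4' ethylene ketal of the target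
Product: 30 target CNP0183058.1, via diacid ketal 29 (not isolated)
Conditions: TBAF (6 equiv), THF, 0 → 23 °C; then 1 M HCl to pH 1, THF/H2O, 23 °C
Reagents that add atoms: water, O
Why: Fluoride-induced fragmentation of both 2-(trimethylsilyl)ethyl esters (loss of ethene and Me3SiF) spares the alkyl ester at C8', and the allylic ketal is then hydrolysed by dilute acid through a stabilised oxocarbenium ion under conditions in which the electron-poor C1' alcohol should not ionise.

## Compound list

1 | dimethyl (R)-malate | COC(=O)C[C@@H](O)C(=O)OC | starting material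
2 | 2,3-dibromopropene | C=C(Br)CBr | starting material
3 | dimethyl (2R,3S)-3-(2-bromoprop-2-en-1-yl)-2-hydroxybutanedioate | COC(=O)[C@@H](CC(Br)=C)[C@@H](O)C(=O)OC | intermediate
4 | propyne | CC#C | starting material
5 | dimethyl (2R,3S)-2-hydroxy-3-(2-methylidenepent-3-yn-1-yl)butanedioate | COC(=O)[C@@H](CC(=C)C#CC)[C@@H](O)C(=O)OC | intermediate
6 | dimethyl (2R,3R)-2-hydroxy-3-methyl-3-(2-methylidenepent-3-yn-1-yl)butanedioate | COC(=O)[C@@](CC(=C)C#CC)(C)[C@@H](O)C(=O)OC | intermediate
7 | (2R,3R)-2-hydroxy-4-methoxy-3-methyl-3-(2-methylidenepent-3-yn-1-yl)-4-oxobutanoic acid | COC(=O)[C@@](CC(=C)C#CC)(C)[C@@H](O)C(=O)O | intermediate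
8 | (2R,3S)-2-hydroxy-3-(hydroxymethyl)-3-methyl-5-methylideneoct-6-ynoic acid (not isolated) | OC[C@@](CC(=C)C#CC)(C)[C@@H](O)C(=O)O | intermediate
9 | (3R,4S)-3-hydroxy-4-methyl-4-(2-methylidenepent-3-yn-1-yl)oxolan-2-one | O=C1OC[C@](C)(CC(=C)C#CC)[C@H]1O | intermediate
10 | (3R,4S)-3-hydroxy-4-methyl-4-(2-oxopent-3-yn-1-yl)oxolan-2-one | O=C1OC[C@](C)(CC(=O)C#CC)[C@H]1O | intermediate
11 | (3R,4S)-3-hydroxy-4-[(3Z)-4-iodo-2-oxopent-3-en-1-yl]-4-methyloxolan-2-one | O=C1OC[C@](C)(CC(=O)/C=C(/C)I)[C@H]1O | intermediate
12 | (4S)-4-[(3Z)-4-iodo-2-oxopent-3-en-1-yl]-4-methyloxolane-2,3-dione | C/C(I)=C/C(=O)C[C@@]1(C)COC(=O)C1=O | intermediate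
13 | (3aS,7aR)-7a-hydroxy-3a,7-dimethyl-3,3a,4,7a-tetrahydro-2-benzofuran-1,5-dione | CC1=CC(=O)C[C@@]2(C)COC(=O)[C@@]12O | intermediate
14 | C4' ethylene ketal of 13 | CC1=CC3(OCCO3)C[C@@]2(C)COC(=O)[C@@]12O | intermediate
15 | lactol of 14 (anomeric mixture) | CC1=CC3(OCCO3)C[C@@]2(C)COC(O)[C@@]12O | intermediate
16 | (8R,9S)-8-ethynyl-9-(hydroxymethyl)-7,9-dimethyl-1,4-dioxaspiro[4.5]dec-6-en-8-ol | CC1=CC3(OCCO3)C[C@@](C)(CO)[C@@]1(O)C#C | intermediate
17 | (R)-mevalonolactone | O=C1C[C@](C)(O)CCO1 | starting material
18 | potassium (R)-mevalonate (not isolated) | [K+].[O-]C(=O)C[C@](C)(O)CCO | intermediate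
19 | benzyl (3R)-3,5-dihydroxy-3-methylpentanoate | O=C(OCc1ccccc1)C[C@](C)(O)CCO | intermediate
20 | (3R)-5-(benzyloxy)-3-hydroxy-3-methyl-5-oxopentanoic acid | O=C(OCc1ccccc1)C[C@](C)(O)CC(=O)O | intermediate
21 | benzyl 2-(trimethylsilyl)ethyl (3S)-3-hydroxy-3-methylpentanedioate | O=C(OCc1ccccc1)C[C@](C)(O)CC(=O)OCC[Si](C)(C)C | intermediate
22 | (3S)-3-hydroxy-3-methyl-5-oxo-5-[2-(trimethylsilyl)ethoxy]pentanoic acid | OC(=O)C[C@](C)(O)CC(=O)OCC[Si](C)(C)C | intermediate
23 | [(8R,9S)-8-ethynyl-8-hydroxy-7,9-dimethyl-1,4-dioxaspiro[4.5]dec-6-en-9-yl]methyl 2-(trimethylsilyl)ethyl (3S)-3-hydroxy-3-methylpentanedioate | CC1=CC3(OCCO3)C[C@@](C)(COC(=O)C[C@](C)(O)CC(=O)OCC[Si](C)(C)C)[C@@]1(O)C#C | intermediate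
24 | (E)-2-(tributylstannyl)ethenyl analogue of 23 | CC1=CC3(OCCO3)C[C@@](C)(COC(=O)C[C@](C)(O)CC(=O)OCC[Si](C)(C)C)[C@@]1(O)/C=C/[Sn](CCCC)(CCCC)CCCC | intermediate
25 | but-2-ynoic acid | CC#CC(=O)O | starting material
26 | (2Z)-3-iodobut-2-enoic acid | C/C(I)=C/C(=O)O | intermediate
27 | 2-(trimethylsilyl)ethyl (2Z)-3-iodobut-2-enoate | C/C(I)=C/C(=O)OCC[Si](C)(C)C | intermediate
28 | bis[2-(trimethylsilyl)ethyl] ester C4' ethylene ketal of the target | CC1=CC3(OCCO3)C[C@@](C)(COC(=O)C[C@](C)(O)CC(=O)OCC[Si](C)(C)C)[C@@]1(O)/C=C/C(C)=C\C(=O)OCC[Si](C)(C)C | intermediate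
29 | C4' ethylene ketal of the target diacid (not isolated) | CC1=CC3(OCCO3)C[C@@](C)(COC(=O)C[C@](C)(O)CC(=O)O)[C@@]1(O)/C=C/C(C)=C\C(=O)O | intermediate
30 | (2Z,4E)-5-[(1R,6S)-6-({[(3R)-4-carboxy-3-hydroxy-3-methylbutanoyl]oxy}methyl)-1-hydroxy-2,6-dimethyl-4-oxocyclohex-2-en-1-yl]-3-methylpenta-2,4-dienoic acid | CC1=CC(=O)C[C@@](C)(COC(=O)C[C@](C)(O)CC(=O)O)[C@@]1(O)/C=C/C(C)=C\C(=O)O | target

## Step count

- Total step count: 22.
- Longest linear sequence: 16 (steps 1–12, 17, 18, 21, 22).

## Steps most likely to fail

**First, step 9.**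
- *What may go wrong.* Divalent chromium may reduce the 1,2-dicarbonyl unit by one electron, or couple it in a pinacol manner. The sluggish β-acyl alkenylchromium may be protonated before it adds. The alkene geometry may be lost.
- *Fallback.* It uses known chemistry: a masked β-acylvinyl anion made by iodine–lithium exchange, followed by a Parham-type cyclisation onto a ketone.
  - It sets out from 11, whose enone carbonyl is masked with (TMSOCH2)2/TMSOTf at −78 °C to give the dioxolane-protected hydroxy lactone iodoalkene F1.
  - Dess–Martin oxidation then gives the dioxolane-protected keto lactone iodoalkene F2.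
  - t-BuLi (2.1 equiv, THF/Et2O/pentane, −100 °C) exchanges the alkenyl iodide faster than it adds to a carbonyl group. The configurationally stable Z-alkenyllithium closes onto the C1' ketone under the same tether control.
  - This comes back to the route at 14 and replaces steps 8–10.

**Second, step 12.**
- *What may go wrong.* The lactol may release too little of its open, neopentyl-type α-hydroxy aldehyde form, so that the diazophosphonate anion decomposes before it condenses.
- *Fallback.* It avoids the lactol altogether.
  - It sets out from 14, which is opened with MeNH(OMe)·HCl/AlMe3 to the Weinreb amide diol F3.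
  - The freed C8' hydroxyl is capped at once with TBSCl/imidazole to give the silyl ether amide F4.
  - DIBAL-H at −78 °C gives the free α-hydroxy aldehyde F5, which can no longer close to a lactol.
  - Ohira–Bestmann homologation gives the silyl-protected alkyne F6, and TBAF removes the silyl group.
  - This comes back to the route at 16.

**Third, step 17.**
- *What may go wrong.* Acylation of the neopentyl C8' hydroxyl may be slow, which leaves time for acyl migration in the activated acid (N-acylurea formation). The unprotected β-hydroxy acyl donor may also close to a β-lactone or lose water.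
- *Fallback.* It masks the β-hydroxyl and uses a mixed anhydride.
  - It sets out from 21, which is silylated with TESOTf/2,6-lutidine to the triethylsilyl ether diester F7.
  - Hydrogenolysis gives the triethylsilyl-protected half ester acid F8.
  - Yamaguchi esterification (2,4,6-trichlorobenzoyl chloride, Et3N, then 16 and DMAP, toluene) gives the protected C8' ester F9.
  - HF·pyridine buffered with pyridine (THF, 0 °C) removes only the triethylsilyl ether.
  - This comes back to the route at 23.

## Further compounds

F1 | step 9 | (3R,4S)-3-hydroxy-4-({2-[(1Z)-2-iodoprop-1-en-1-yl]-1,3-dioxolan-2-yl}methyl)-4-methyloxolan-2-one | O=C1OC[C@](C)(CC2(OCCO2)/C=C(/C)I)[C@H]1O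
F2 | step 9 | (4S)-4-({2-[(1Z)-2-iodoprop-1-en-1-yl]-1,3-dioxolan-2-yl}methyl)-4-methyloxolane-2,3-dione | O=C1OC[C@](C)(CC2(OCCO2)/C=C(/C)I)C1=O
F3 | step 12 | (8R,9S)-8-hydroxy-9-(hydroxymethyl)-N-methoxy-N,7,9-trimethyl-1,4-dioxaspiro[4.5]dec-6-ene-8-carboxamide | CC1=CC3(OCCO3)C[C@@](C)(CO)[C@@]1(O)C(=O)N(C)OC
F4 | step 12 | C8' tert-butyldimethylsilyl ether of F3 | CC1=CC3(OCCO3)C[C@@](C)(CO[Si](C)(C)C(C)(C)C)[C@@]1(O)C(=O)N(C)OC
F5 | step 12 | (8R,9S)-9-{[(tert-butyldimethylsilyl)oxy]methyl}-8-hydroxy-7,9-dimethyl-1,4-dioxaspiro[4.5]dec-6-ene-8-carbaldehyde | CC1=CC3(OCCO3)C[C@@](C)(CO[Si](C)(C)C(C)(C)C)[C@@]1(O)C=O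
F6 | step 12 | C8' tert-butyldimethylsilyl ether of 16 | CC1=CC3(OCCO3)C[C@@](C)(CO[Si](C)(C)C(C)(C)C)[C@@]1(O)C#C
F7 | step 17 | benzyl 2-(trimethylsilyl)ethyl 3-methyl-3-[(triethylsilyl)oxy]pentanedioate (configuration as in 21) | O=C(OCc1ccccc1)C[C@](C)(O[Si](CC)(CC)CC)CC(=O)OCC[Si](C)(C)C
F8 | step 17 | 3-methyl-5-oxo-3-[(triethylsilyl)oxy]-5-[2-(trimethylsilyl)ethoxy]pentanoic acid (configuration as in 22) | OC(=O)C[C@](C)(O[Si](CC)(CC)CC)CC(=O)OCC[Si](C)(C)C
F9 | step 17 | triethylsilyl ether of 23 at the HMG hydroxyl | CC1=CC3(OCCO3)C[C@@](C)(COC(=O)C[C@](C)(O[Si](CC)(CC)CC)CC(=O)OCC[Si](C)(C)C)[C@@]1(O)C#C
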